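Both tetrahydrofuran rings are taken apart at once, at the C8'–C8 bond and the O–C7 bond, leaving an acyclic epoxy allyl ether. This works because in the 3,7-dioxabicyclo[3.3.0]octane core the stereocentres C7', C8', C8 and C7 are neighbours in one unbroken sequence, so the preset C7' carbinol alone dictates the other three as the rings form. In a single flask Cp2TiCl turns the oxirane into a C8' radical that closes 5-exo onto the sinapyl alkene, and iodine then lets the C9' oxygen close ring two at C7. The substrate is a (7'S)-epoxy sinapyl ether (guaiacyl phenol as TIPS ether, syringyl phenol as benzyl ether); the glycerol arm is added afterwards by anti-aldol.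

Key step: step 8

Numbering used below: C7/C8/C9 = syringyl C3 unit, C7'/C8'/C9' = central guaiacyl C3 unit, C7''/C8''/C9'' = glycerol arm.

Assumption: the controller enantiomer that gives the (2R,3R)-anti adduct in step 10 is taken to be (S,S); this would be confirmed on a simple model ester first, and the (R,R)-controller used instead if the sense is opposite.

Step 1
Reactants: 1 vanillin
Product: 2 3-methoxy-4-(triisopropylsilyloxy)benzaldehyde
Conditions: TIPSCl, imidazole, DMF, 0 °C → rt
Reagents that add atoms: triisopropylsilyl chloride, CC(C)[Si](Cl)(C(C)C)C(C)C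
Why: Phenol silylation (silyl ether formation); the bulky aryl TIPS ether should survive the Grignard, titanium alkoxide, NaH/THF and radical steps and is later removed by fluoride without touching a benzyl ether.

Step 2
Reactants: 2 3-methoxy-4-(triisopropylsilyloxy)benzaldehyde; 3 vinylmagnesium bromide
Product: 4 rac-1-[3-methoxy-4-(triisopropylsilyloxy)phenyl]prop-2-en-1-ol
Conditions: CH2=CHMgBr, THF, −78 → 0 °C; aq. NH4Cl
Reagents that add atoms: vinylmagnesium bromide (3), C=C[Mg]Br
Why: Grignard 1,2-addition to the aldehyde; the carbinol is made racemic on purpose because the next step resolves it.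

Step 3
Reactants: 4 rac-1-[3-methoxy-4-(triisopropylsilyloxy)phenyl]prop-2-en-1-ol
Product: 5 (S)-[3-methoxy-4-(triisopropylsilyloxy)phenyl][(2R)-oxiran-2-yl]methanol (erythro epoxy alcohol; 7'S,8'R)
Conditions: Ti(OiPr)4 (0.2 equiv), diisopropyl L-(+)-tartrate (0.3 equiv), t-BuOOH (0.5 equiv), 4 Å MS, CH2Cl2, −20 °C
Reagents that add atoms: tert-butyl hydroperoxide, CC(C)(C)OO
Why: Sharpless kinetic resolution (titanium–tartrate epoxidation of a secondary allylic alcohol): with the L-tartrate the (R)-carbinol of 4 is epoxidised much faster than its mirror image and gives the erythro product, so stopping near half conversion should give 5 with C7' resolved (it reads S only because the oxirane carbon now outranks the aryl group) while the unreacted (S)-alcohol is separated; the oxirane centre set here by the catalyst is destroyed in step 8, so only C7' matters.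

Step 4
Reactants: 6 syringaldehyde
Product: 7 4-(benzyloxy)-3,5-dimethoxybenzaldehyde
Conditions: BnBr, K2CO3, DMF, rt
Reagents that add atoms: benzyl bromide, BrCc1ccccc1
Why: Williamson ether synthesis on the phenoxide; the benzyl ether is orthogonal to the TIPS ether of the other ring and leaves at the very end by hydrogenolysis.

Step 5
Reactants: 7 4-(benzyloxy)-3,5-dimethoxybenzaldehyde; 3 vinylmagnesium bromide
Product: 8 rac-1-[4-(benzyloxy)-3,5-dimethoxyphenyl]prop-2-en-1-ol
Conditions: CH2=CHMgBr, THF, −78 → 0 °C; aq. NH4Cl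
Reagents that add atoms: vinylmagnesium bromide (3), C=C[Mg]Br
Why: Grignard 1,2-addition to the aldehyde; the carbinol centre needs no control because it disappears in the next step.

Step 6
Reactants: 8 rac-1-[4-(benzyloxy)-3,5-dimethoxyphenyl]prop-2-en-1-ol
Product: 9 2-(benzyloxy)-5-[(E)-3-bromoprop-1-en-1-yl]-1,3-dimethoxybenzene (O-benzylsinapyl bromide)
Conditions: PBr3, Et2O, 0 °C; used crude at once
Reagents that add atoms: phosphorus tribromide, BrP(Br)Br
Why: Bromination with allylic transposition (SN1/SN2' substitution): the activated carbinol ionises to the aryl-stabilised allyl cation and bromide adds at the terminal carbon, which should give the conjugated primary (E)-bromide as the thermodynamic product.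

Step 7
Reactants: 5 (S)-[3-methoxy-4-(triisopropylsilyloxy)phenyl][(2R)-oxiran-2-yl]methanol; 9 O-benzylsinapyl bromide
Product: 10 (2R)-2-[(S)-{[(E)-3-[4-(benzyloxy)-3,5-dimethoxyphenyl]prop-2-en-1-yl]oxy}[3-methoxy-4-(triisopropylsilyloxy)phenyl]methyl]oxirane (erythro epoxy sinapyl ether; 7'S,8'R)
Conditions: NaH, THF, 0 °C; then 9, Bu4NI (cat.), 0 °C → rt
Reagents that add atoms: none
Why: Williamson ether synthesis: the sodium alkoxide of 5 displaces halide from the primary allylic bromide (iodide after exchange in the flask); THF at 0 °C is chosen over DMF so that the aryl silyl ether is not cleaved and O-alkylation outruns Payne rearrangement, and neither stereocentre is touched.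

Step 8
Reactants: 10 erythro epoxy sinapyl ether
Product: 13 (1R,3aS,4R,6aS)-4-[4-(benzyloxy)-3,5-dimethoxyphenyl]-1-[3-methoxy-4-(triisopropylsilyloxy)phenyl]tetrahydro-1H,3H-furo[3,4-c]furan (7R,7'R,8S,8'S), via C7-Ti(Cl)Cp2 tetrahydrofuran 11 (not isolated), via benzylic iodide 12 (not isolated)
Conditions: Cp2TiCl2 (2.5 equiv), Zn dust, THF, rt (forms Cp2TiCl); 10 added slowly; then I2, rt → 60 °C
Reagents that add atoms: none
Why: Cp2TiCl (trivalent titanium) transfers one electron to the oxirane and cleaves its C8'–O bond towards the more substituted carbon, giving the secondary C8' radical with the C9' oxygen held as a titanium alkoxide; this radical adds 5-exo-trig to C8 of the sinapyl alkene (ring one, bond C8'–C8) and the syringyl-stabilised C7 radical is captured by a second Cp2TiCl as 11. Iodine converts 11 into benzylic iodide 12, which ionises readily beside the electron-rich ring and is trapped by the C9' oxygen in a 5-exo-tet, SN1-like etherification (ring two, bond O–C7). The closest known reaction type is the titanocene-mediated reductive epoxide opening with radical cyclisation of epoxy cinnamyl ethers followed by iodine-induced ring closure, as used for furofuran lignans. C8' and C8 are set in the chair-like 5-exo transition state, where the C7' aryl group sits pseudo-equatorial (C7'/C8' trans) and the substituent on the radical carbon closes cis to the new C8 side chain (C8'/C8 cis, the only arrangement that can give the cis-fused bicycle). C7 is set in the ionic closure, which should place the syringyl ring on the convex (exo) face. Only diastereoselectivity relative to the preset C7' centre is needed, because the oxirane stereocentre becomes a planar radical and both epoxide epimers would converge.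

Step 9
Reactants: 13 silyl-protected furofuran; 14 tert-butyl bromoacetate
Product: 16 tert-butyl 2-{4-[(1R,3aS,4R,6aS)-4-[4-(benzyloxy)-3,5-dimethoxyphenyl]tetrahydro-1H,3H-furo[3,4-c]furan-1-yl]-2-methoxyphenoxy}acetate, via free phenol 15 (not isolated)
Conditions: TBAF, THF, 0 °C; then BrCH2CO2t-Bu, 0 °C → rt
Reagents that add atoms: tert-butyl bromoacetate (14), CC(C)(C)OC(=O)CBr
Why: Fluoride desilylation followed by Williamson O-alkylation in one flask: TBAF cleaves the aryl Si–O bond and the tetrabutylammonium phenoxide of 15 is alkylated directly by the α-bromo ester; nothing acidic is present, so the furofuran stereocentres and the benzyl ether should be untouched.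

Step 10
Reactants: 16 tert-butyl aryloxyacetate; 17 4-(benzyloxy)-3-methoxybenzaldehyde (O-benzylvanillin, commercial)
Product: 18 tert-butyl (2R,3R)-3-[4-(benzyloxy)-3-methoxyphenyl]-2-{4-[(1R,3aS,4R,6aS)-4-[4-(benzyloxy)-3,5-dimethoxyphenyl]tetrahydro-1H,3H-furo[3,4-c]furan-1-yl]-2-methoxyphenoxy}-3-hydroxypropanoate (anti adduct)
Conditions: (S,S)-TsNHCH(Ph)CH(Ph)NHTs, BBr3, CH2Cl2, rt, then evaporation; 16, Et3N, toluene, −78 °C; 17, −78 °C; pH 7 buffer
Reagents that add atoms: 4-(benzyloxy)-3-methoxybenzaldehyde (17), COc1cc(C=O)ccc1OCc1ccccc1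
Why: Reagent-controlled boron aldol of a tert-butyl ester with a C2-symmetric 1,2-diphenylethylenediamine bis(sulfonamide) bromoborane (diazaborolidine), a method established for tert-butyl propionate and tert-butyl bromoacetate: the bromoborane and Et3N should give the boron enolate geometry that reacts through a closed chair transition state to the anti adduct, while the chiral diamine backbone blocks one enolate face, so C7'' and C8'' are both set by the reagent and not by the remote furofuran.

Step 11
Reactants: 18 anti-aldol tert-butyl ester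
Product: 19 (1R,2S)-1-[4-(benzyloxy)-3-methoxyphenyl]-2-{4-[(1R,3aS,4R,6aS)-4-[4-(benzyloxy)-3,5-dimethoxyphenyl]tetrahydro-1H,3H-furo[3,4-c]furan-1-yl]-2-methoxyphenoxy}propane-1,3-diol
Conditions: LiAlH4, THF, 0 °C
Reagents that add atoms: none
Why: Hydride reduction of the ester to the primary alcohol; no stereocentre is touched (C8'' changes from R to S in name only) and aryl ethers, benzyl ethers and the furofuran are inert to LiAlH4.

Step 12
Reactants: 19 di-O-benzyl derivative of the target
Product: 20 target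
Conditions: H2 (1 atm), Pd/C, EtOAc–MeOH, rt, stopped on consumption of 19
Reagents that add atoms: none
Why: Catalytic hydrogenolysis of the two aryl benzyl ethers; under neutral conditions at 1 atm these should be cleaved well before the benzylic C–O bonds of the furofuran or the C7'' carbinol.

Compound list
1 | vanillin (4-hydroxy-3-methoxybenzaldehyde) | COc1cc(C=O)ccc1O | starting material
2 | 3-methoxy-4-(triisopropylsilyloxy)benzaldehyde | COc1cc(C=O)ccc1O[Si](C(C)C)(C(C)C)C(C)C | intermediate
3 | vinylmagnesium bromide | C=C[Mg]Br | starting material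
4 | rac-1-[3-methoxy-4-(triisopropylsilyloxy)phenyl]prop-2-en-1-ol | COc1cc(C(O)C=C)ccc1O[Si](C(C)C)(C(C)C)C(C)C | intermediate
5 | (S)-[3-methoxy-4-(triisopropylsilyloxy)phenyl][(2R)-oxiran-2-yl]methanol (erythro) | COc1cc([C@H](O)[C@H]2CO2)ccc1O[Si](C(C)C)(C(C)C)C(C)C | intermediate
6 | syringaldehyde (4-hydroxy-3,5-dimethoxybenzaldehyde) | COc1cc(C=O)cc(OC)c1O | starting material
7 | 4-(benzyloxy)-3,5-dimethoxybenzaldehyde | COc1cc(C=O)cc(OC)c1OCc1ccccc1 | intermediate
8 | rac-1-[4-(benzyloxy)-3,5-dimethoxyphenyl]prop-2-en-1-ol | COc1cc(C(O)C=C)cc(OC)c1OCc1ccccc1 | intermediate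
9 | 2-(benzyloxy)-5-[(E)-3-bromoprop-1-en-1-yl]-1,3-dimethoxybenzene | COc1cc(/C=C/CBr)cc(OC)c1OCc1ccccc1 | intermediate
10 | (2R)-2-[(S)-{[(E)-3-[4-(benzyloxy)-3,5-dimethoxyphenyl]prop-2-en-1-yl]oxy}[3-methoxy-4-(triisopropylsilyloxy)phenyl]methyl]oxirane (key-step precursor) | COc1cc([C@H](OC/C=C/c2cc(OC)c(OCc3ccccc3)c(OC)c2)[C@H]2CO2)ccc1O[Si](C(C)C)(C(C)C)C(C)C | intermediate
11 | (2R,3S,4S)-2-aryl-3-[Cp2Ti(Cl)-oxymethyl]-4-[aryl(Cp2TiCl)methyl]tetrahydrofuran, C7 unassigned | COc1cc([C@@H]2OC[C@@H](C(c3cc(OC)c(OCc4ccccc4)c(OC)c3)[Ti+2]Cl)[C@H]2CO[Ti+2]Cl)ccc1O[Si](C(C)C)(C(C)C)C(C)C.c1cc[cH-]c1.c1cc[cH-]c1.c1cc[cH-]c1.c1cc[cH-]c1 | intermediate (not isolated)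
12 | (2R,3S,4S)-2-aryl-3-[Cp2Ti(Cl)-oxymethyl]-4-[aryl(iodo)methyl]tetrahydrofuran, C7 unassigned | COc1cc([C@@H]2OC[C@@H](C(I)c3cc(OC)c(OCc4ccccc4)c(OC)c3)[C@H]2CO[Ti+2]Cl)ccc1O[Si](C(C)C)(C(C)C)C(C)C.c1cc[cH-]c1.c1cc[cH-]c1 | intermediate (not isolated)
13 | (1R,3aS,4R,6aS)-4-[4-(benzyloxy)-3,5-dimethoxyphenyl]-1-[3-methoxy-4-(triisopropylsilyloxy)phenyl]tetrahydro-1H,3H-furo[3,4-c]furan (key-step product) | COc1cc([C@@H]2OC[C@@H]3[C@H]2CO[C@H]3c2cc(OC)c(OCc4ccccc4)c(OC)c2)ccc1O[Si](C(C)C)(C(C)C)C(C)C | intermediate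
14 | tert-butyl bromoacetate | CC(C)(C)OC(=O)CBr | starting material
15 | 4-[(1R,3aS,4R,6aS)-4-[4-(benzyloxy)-3,5-dimethoxyphenyl]tetrahydro-1H,3H-furo[3,4-c]furan-1-yl]-2-methoxyphenol (in the flask as its tetrabutylammonium salt) | COc1cc([C@@H]2OC[C@@H]3[C@H]2CO[C@H]3c2cc(OC)c(OCc4ccccc4)c(OC)c2)ccc1O | intermediate (not isolated)
16 | tert-butyl 2-{4-[(1R,3aS,4R,6aS)-4-[4-(benzyloxy)-3,5-dimethoxyphenyl]tetrahydro-1H,3H-furo[3,4-c]furan-1-yl]-2-methoxyphenoxy}acetate | COc1cc([C@@H]2OC[C@@H]3[C@H]2CO[C@H]3c2cc(OC)c(OCc4ccccc4)c(OC)c2)ccc1OCC(=O)OC(C)(C)C | intermediate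
17 | 4-(benzyloxy)-3-methoxybenzaldehyde (O-benzylvanillin) | COc1cc(C=O)ccc1OCc1ccccc1 | starting material
18 | tert-butyl (2R,3R)-3-[4-(benzyloxy)-3-methoxyphenyl]-2-{4-[(1R,3aS,4R,6aS)-4-[4-(benzyloxy)-3,5-dimethoxyphenyl]tetrahydro-1H,3H-furo[3,4-c]furan-1-yl]-2-methoxyphenoxy}-3-hydroxypropanoate | COc1cc([C@@H](O)[C@H](C(=O)OC(C)(C)C)Oc2ccc([C@@H]3OC[C@@H]4[C@H]3CO[C@H]4c3cc(OC)c(OCc4ccccc4)c(OC)c3)cc2OC)ccc1OCc1ccccc1 | intermediate
19 | (1R,2S)-1-[4-(benzyloxy)-3-methoxyphenyl]-2-{4-[(1R,3aS,4R,6aS)-4-[4-(benzyloxy)-3,5-dimethoxyphenyl]tetrahydro-1H,3H-furo[3,4-c]furan-1-yl]-2-methoxyphenoxy}propane-1,3-diol | COc1cc([C@@H](O)[C@H](CO)Oc2ccc([C@@H]3OC[C@@H]4[C@H]3CO[C@H]4c3cc(OC)c(OCc4ccccc4)c(OC)c3)cc2OC)ccc1OCc1ccccc1 | intermediate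
20 | (1R,2S)-1-(4-hydroxy-3-methoxyphenyl)-2-{4-[(1R,3aS,4R,6aS)-4-(4-hydroxy-3,5-dimethoxyphenyl)tetrahydro-1H,3H-furo[3,4-c]furan-1-yl]-2-methoxyphenoxy}propane-1,3-diol | COc1cc([C@@H](O)[C@H](CO)Oc2ccc([C@@H]3OC[C@@H]4[C@H]3CO[C@H]4c3cc(OC)c(O)c(OC)c3)cc2OC)ccc1O | target

Total step count: 12. Longest linear sequence: 9 steps (1, 2, 3, 7, 8, 9, 10, 11, 12).

Steps most likely to fail

1. Step 8. The C7 radical may be reduced or lost before iodination, so that the second ring has no leaving group to close on. The cis selectivity between C8' and C8 in the radical closure may be incomplete, and the trans isomer cannot form the bicycle. The ionic closure may also give a mixture at C7. Fallback: set out from 10. The same Cp2TiCl opening and 5-exo cyclisation is run but quenched with dilute aqueous acid instead of iodine, so that the C7–titanium bond is protonated and the monocyclic tetrahydrofuran alcohol F1 is isolated. Ring two is then closed in a separate oxidative step with DDQ in CH2Cl2 at rt: hydride is abstracted from the electron-rich syringyl CH2 and the C9' hydroxyl adds to the resulting benzylic cation, a known oxidative cyclisation of 4-benzyl-3-hydroxymethyltetrahydrofuran lignans to furofurans. The route is rejoined at 13.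

2. Step 10. The α-aryloxy group may change the enolate geometry or the facial bias, which would erode anti selectivity or reverse the sense. The Lewis-acidic boron bromide may also open or epimerise the benzylic ether carbons of the furofuran. Fallback: set out from 13, desilylated as in step 9 but worked up to isolate phenol 15. Alkylation with (R)-4-benzyl-3-(bromoacetyl)oxazolidin-2-one (K2CO3, acetone) gives acyl oxazolidinone F2. An Evans syn-aldol (Bu2BOTf, iPr2NEt, CH2Cl2, −78 → 0 °C, aldehyde 17) gives syn adduct F3, with C8'' correct and C7'' of the wrong sense. LiBH4 (THF, trace water) removes the auxiliary to give threo diol F4. Selective acylation of the primary alcohol (PivCl, pyridine, 0 °C) gives pivalate F5. Mitsunobu inversion at the C7'' carbinol (4-nitrobenzoic acid, PPh3, DIAD, THF) gives inverted diester F6. K2CO3 in MeOH cleaves both esters and the route is rejoined at 19.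

3. Step 7. The epoxy alkoxide may undergo Payne rearrangement before O-alkylation, and the electron-rich allylic bromide may decompose or ionise under the basic conditions. Fallback: set out from 8 and 5. Carbinol 8 is acetylated (Ac2O, pyridine, DMAP) to branched allylic acetate F7. The ether bond is then made by Tsuji–Trost allylic etherification: 5 is converted into its zinc alkoxide with Et2Zn (0.5 equiv, THF) and coupled with F7 using catalytic Pd(OAc)2 and 2-(di-tert-butylphosphino)biphenyl at rt. The alkoxide should attack the unsubstituted terminus of the aryl-allyl palladium intermediate and give the linear (E)-ether without a free alkoxide or an allylic bromide. The route is rejoined at 10.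

Further compounds
F1 | step 8 | [(2R,3S,4S)-4-[4-(benzyloxy)-3,5-dimethoxybenzyl]-2-[3-methoxy-4-(triisopropylsilyloxy)phenyl]tetrahydrofuran-3-yl]methanol | COc1cc([C@@H]2OC[C@@H](Cc3cc(OC)c(OCc4ccccc4)c(OC)c3)[C@H]2CO)ccc1O[Si](C(C)C)(C(C)C)C(C)C
F2 | step 10 | (R)-4-benzyl-3-(2-{4-[(1R,3aS,4R,6aS)-4-[4-(benzyloxy)-3,5-dimethoxyphenyl]tetrahydro-1H,3H-furo[3,4-c]furan-1-yl]-2-methoxyphenoxy}acetyl)oxazolidin-2-one | COc1cc([C@@H]2OC[C@@H]3[C@H]2CO[C@H]3c2cc(OC)c(OCc4ccccc4)c(OC)c2)ccc1OCC(=O)N1[C@H](Cc2ccccc2)COC1=O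
F3 | step 10 | (R)-4-benzyl-3-[(2R,3S)-3-[4-(benzyloxy)-3-methoxyphenyl]-2-(aryloxy)-3-hydroxypropanoyl]oxazolidin-2-one (syn adduct; aryloxy as in 16) | COc1cc([C@H](O)[C@H](C(=O)N2[C@H](Cc3ccccc3)COC2=O)Oc2ccc([C@@H]3OC[C@@H]4[C@H]3CO[C@H]4c3cc(OC)c(OCc4ccccc4)c(OC)c3)cc2OC)ccc1OCc1ccccc1
F4 | step 10 | (1S,2S)-1-[4-(benzyloxy)-3-methoxyphenyl]-2-(aryloxy)propane-1,3-diol (threo diol; aryloxy as in 16) | COc1cc([C@H](O)[C@H](CO)Oc2ccc([C@@H]3OC[C@@H]4[C@H]3CO[C@H]4c3cc(OC)c(OCc4ccccc4)c(OC)c3)cc2OC)ccc1OCc1ccccc1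
F5 | step 10 | (2S,3S)-3-[4-(benzyloxy)-3-methoxyphenyl]-2-(aryloxy)-3-hydroxypropyl pivalate | COc1cc([C@H](O)[C@H](COC(=O)C(C)(C)C)Oc2ccc([C@@H]3OC[C@@H]4[C@H]3CO[C@H]4c3cc(OC)c(OCc4ccccc4)c(OC)c3)cc2OC)ccc1OCc1ccccc1
F6 | step 10 | (1R,2S)-1-[4-(benzyloxy)-3-methoxyphenyl]-2-(aryloxy)-3-(pivaloyloxy)propyl 4-nitrobenzoate | COc1cc([C@@H](OC(=O)c2ccc(cc2)[N+](=O)[O-])[C@H](COC(=O)C(C)(C)C)Oc2ccc([C@@H]3OC[C@@H]4[C@H]3CO[C@H]4c3cc(OC)c(OCc4ccccc4)c(OC)c3)cc2OC)ccc1OCc1ccccc1
F7 | step 7 | rac-1-[4-(benzyloxy)-3,5-dimethoxyphenyl]prop-2-en-1-yl acetate | COc1cc(C(OC(C)=O)C=C)cc(OC)c1OCc1ccccc1
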